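## Retrosynthetic overview

1. Feature: the only stereocentre is C2 of flavanone ring C, at one end of the O1–C2 bond. O1 sits on ring A next to C8, which carries the C8–C8'' biaryl bond. Opening O1–C2 therefore gives an (E)-2'-hydroxychalcone that already bears the finished flavone at C3'.
2. Last disconnections: O5–CH3 and O5''–CH3 (BCl3), then O1–C2 (chalcone isomerase, sets 2S). The methyl on O6' of the chalcone leaves O2' as the only oxygen able to close ring C, which fixes the 8-linkage.
3. The chalcone–flavone comes from a C2-symmetric bis-chalcone by oxidative closure of one half (flavone ring C''). The bis-chalcone comes from a twofold Claisen–Schmidt condensation that brings in both B rings.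
4. The C8–C8'' bond comes from Ullmann homocoupling of a 3-iodoacetophenone made from 2,4,6-trihydroxyacetophenone. O4 carries MOM, one ortho oxygen carries methyl, and the other ortho oxygen carries benzyl for the coupling only.
5. Order of ring formation: both A rings and both B rings are bought, flavone ring C'' closes in step 9, and flavanone ring C closes in step 11.

Key step: step 11

Assumption: the target SMILES defines C2 only; the C8–C8'' axis carries four ortho oxygens and should be configurationally stable, so all biaryl intermediates are racemic at the axis and the final (2S) product is a pair of atropisomers, separated by HPLC only if one axial form is wanted.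

## Route

Step 1
Reactants: 1 2,4,6-trihydroxyacetophenone (dried)
Product: 2 1-[2,6-dihydroxy-4-(methoxymethoxy)phenyl]ethanone
Conditions: MOMCl (1.0 equiv), iPr2NEt, THF, 0 °C
Reagents that add atoms: chloromethyl methyl ether (MOMCl), COCCl
Why: O-Alkylation of a phenol with an alpha-chloro ether: the 4-OH is the most acidic hydroxyl and the only one that cannot hydrogen-bond to the acetyl oxygen, so one equivalent of MOMCl should go mainly there and leave the two equivalent ortho hydroxyls free.

Step 2
Reactants: 2 1-[2,6-dihydroxy-4-(methoxymethoxy)phenyl]ethanone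
Product: 3 1-[2-hydroxy-6-methoxy-4-(methoxymethoxy)phenyl]ethanone
Conditions: MeI (1.1 equiv), K2CO3, acetone, rt
Reagents that add atoms: iodomethane, CI
Why: Williamson ether synthesis: the two ortho hydroxyls of 2 are equivalent, and once one is methylated the other is held in a strong chelate with the acetyl oxygen and reacts far more slowly, so the reaction should stop at the monomethyl ether and place the methyl on the oxygen that becomes O5 or O5''.

Step 3
Reactants: 3 1-[2-hydroxy-6-methoxy-4-(methoxymethoxy)phenyl]ethanone
Product: 4 1-[2-hydroxy-3-iodo-6-methoxy-4-(methoxymethoxy)phenyl]ethanone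
Conditions: NIS (1.0 equiv), MeCN, 0 °C to rt, dark
Reagents that add atoms: N-iodosuccinimide, O=C1CCC(=O)N1I
Why: Electrophilic aromatic iodination without added acid, which spares the MOM acetal; chelated 2-hydroxy-4,6-dialkoxyacetophenones are known to take halogen at C3, ortho to the free phenol, and this is why the iodine is put in while O2 is still unprotected.

Step 4
Reactants: 4 1-[2-hydroxy-3-iodo-6-methoxy-4-(methoxymethoxy)phenyl]ethanone
Product: 5 1-[2-(benzyloxy)-3-iodo-6-methoxy-4-(methoxymethoxy)phenyl]ethanone
Conditions: BnBr, K2CO3, DMF, 60 °C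
Reagents that add atoms: benzyl bromide, BrCc1ccccc1
Why: Williamson benzylation; the phenol must be capped because a free ortho hydroxyl would protonate the arylcopper species of the Ullmann step, and benzyl is chosen because it can be taken off later under neutral conditions without touching the MOM and methyl ethers.

Step 5
Reactants: 5 1-[2-(benzyloxy)-3-iodo-6-methoxy-4-(methoxymethoxy)phenyl]ethanone (two molecules)
Product: 6 3,3'-diacetyl-2,2'-bis(benzyloxy)-4,4'-dimethoxy-6,6'-bis(methoxymethoxy)biphenyl (racemic axis)
Conditions: activated Cu powder (excess), DMF, 150 °C, Ar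
Reagents that add atoms: none
Why: Ullmann homocoupling, established for 3-iodo-2,4,6-trialkoxyacetophenones, joins the two iodine-bearing carbons to give the tetra-ortho-oxygenated biaryl bond (future C8–C8'') as a racemic, C2-symmetric axis.

Step 6
Reactants: 6 3,3'-diacetyl-2,2'-bis(benzyloxy)-4,4'-dimethoxy-6,6'-bis(methoxymethoxy)biphenyl
Product: 7 3,3'-diacetyl-4,4'-dimethoxy-6,6'-bis(methoxymethoxy)biphenyl-2,2'-diol
Conditions: H2 (1 atm), Pd/C, EtOAc, rt
Reagents that add atoms: none
Why: Catalytic hydrogenolysis cleaves only the two benzylic C–O bonds and so frees exactly the two phenols beside the biaryl bond (future O1 and O1''), while MOM ethers, methyl ethers and the hindered electron-rich aryl ketones are inert under these conditions.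

Step 7
Reactants: 8 4-hydroxybenzaldehyde
Product: 9 4-(methoxymethoxy)benzaldehyde
Conditions: MOMCl, iPr2NEt, CH2Cl2, 0 °C to rt
Reagents that add atoms: chloromethyl methyl ether (MOMCl), COCCl
Why: MOM protection of the phenol stops phenoxide formation from deactivating the aldehyde in the aldol step and uses the same protecting group as O4, so that one acid treatment removes all of them later.

Step 8
Reactants: 7 3,3'-diacetyl-4,4'-dimethoxy-6,6'-bis(methoxymethoxy)biphenyl-2,2'-diol; 9 4-(methoxymethoxy)benzaldehyde (2.5 equiv)
Product: 10 (2E,2'E)-1,1'-[2,2'-dihydroxy-4,4'-dimethoxy-6,6'-bis(methoxymethoxy)biphenyl-3,3'-diyl]bis{3-[4-(methoxymethoxy)phenyl]prop-2-en-1-one} (bis-chalcone)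
Conditions: KOH, EtOH–THF, rt; then cold aq. citric acid to pH 6
Reagents that add atoms: none
Why: Twofold Claisen–Schmidt condensation: each methyl ketone enolate adds to 9 and E1cB loss of water gives the conjugated (E)-enone, the strongly basic medium keeps the 2'-phenoxides open as chalcones, and cold neutralisation to about pH 6 avoids MOM loss and ring closure.

Step 9
Reactants: 10 bis-chalcone
Product: 11 (E)-1-[2-hydroxy-6-methoxy-4-(methoxymethoxy)-3-{5-methoxy-7-(methoxymethoxy)-2-[4-(methoxymethoxy)phenyl]-4-oxo-4H-chromen-8-yl}phenyl]-3-[4-(methoxymethoxy)phenyl]prop-2-en-1-one (MOM-protected chalcone–flavone)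
Conditions: I2 (10 mol %), DMSO, 110 °C, HPLC control, stopped at partial conversion; aq. Na2S2O3 work-up
Reagents that add atoms: none
Why: Iodine-catalysed oxidative cyclisation of a 2'-hydroxychalcone to a flavone (closure through O2', iodination alpha to the ketone, loss of HI, re-oxidation of HI by DMSO) is standard chemistry; since the two halves of 10 are equivalent and react independently the run is stopped at partial conversion, 11 is separated on silica from unchanged 10 (recycled) and from doubly cyclised material, and the MOM ethers, none of which is peri to a carbonyl, should hold at the low HI level.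

Step 10
Reactants: 11 MOM-protected chalcone–flavone
Product: 12 (E)-1-[2,4-dihydroxy-3-(7-hydroxy-2-(4-hydroxyphenyl)-5-methoxy-4-oxo-4H-chromen-8-yl)-6-methoxyphenyl]-3-(4-hydroxyphenyl)prop-2-en-1-one (chalcone–flavone, key-step precursor)
Conditions: conc. HCl (to pH 1), MeOH–THF, rt; reversed-phase chromatography
Reagents that add atoms: none
Why: Acid-catalysed acetal exchange with methanol removes all four MOM groups at room temperature, conditions under which 2'-hydroxy-6'-methoxychalcones of the xanthohumol type are known to stay open, and reversed-phase chromatography removes any trace of racemic flavanone before the enzymatic step.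

Step 11
Reactants: 12 chalcone–flavone
Product: 13 (2S)-7-hydroxy-8-[7-hydroxy-2-(4-hydroxyphenyl)-5-methoxy-4-oxo-4H-chromen-8-yl]-2-(4-hydroxyphenyl)-5-methoxy-2,3-dihydro-4H-chromen-4-one (5,5''-di-O-methyl ether of the target)
Conditions: recombinant chalcone isomerase (type 2 enzyme of Medicago sativa, or the best hit of an isomerase panel), KH2PO4/K2HPO4 buffer (50 mM, pH 6.8), DMSO (5 vol %), substrate fed in portions, 25 °C, N2, dark
Reagents that add atoms: none
Why: Proposed new method: the enzyme is expected to bind the enone of 12 in the s-trans conformation, hold the ionised O2' (the phenol between the acyl carbon C1' and the biaryl carbon C3') over the Si face of the beta-carbon and stabilise the developing enolate through its hydrogen-bond network, after which C3 is protonated. The closest known reaction type is the chalcone isomerase cyclisation of naringenin chalcone and of 6'-deoxychalcones such as isoliquiritigenin to (2S)-flavanones; a type 2 (legume) enzyme is chosen because it does not need a free 6'-hydroxyl, but neither a 6'-methoxy nor a 3'-aryl chalcone is a known substrate, so a panel of plant and bacterial isomerases and, if needed, widening of the cleft around C3' by mutagenesis belong to the step. Ring C of the flavanone closes by a 6-endo-trig oxa-Michael addition that forms O1–C2. C2 is set as (S) by the active site alone, since 12 has no stereocentre and its racemic biaryl axis lies away from the reacting face, so the axis can at most make the two atropisomers react at different rates. The step needs site selectivity between the two ortho oxygens, secured by the methyl group on O6', and a slow uncatalysed closure, secured by pH 6.8 and by the known sluggishness of 2'-hydroxy-6'-methoxychalcones towards ring closure without acid, base or heat. The driving force is relief of the twisted, doubly ortho-substituted aryl enone, and the neutral medium does not reopen the flavanone, so the configuration should persist.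

Step 12
Reactants: 13 5,5''-di-O-methyl ether of the target
Product: 14 (2S)-5,7-dihydroxy-8-[5,7-dihydroxy-2-(4-hydroxyphenyl)-4-oxo-4H-chromen-8-yl]-2-(4-hydroxyphenyl)-2,3-dihydro-4H-chromen-4-one (target)
Conditions: BCl3 (excess, 1 M in CH2Cl2), CH2Cl2, −78 to −10 °C; then ice-cold 0.5 M aq. HCl
Reagents that add atoms: none
Why: Chelation-directed cleavage of aryl methyl ethers: BCl3 binds each C4 carbonyl oxygen together with its peri methoxy oxygen (O5 and O5''), chloride takes the methyl group as MeCl and a six-membered boron chelate results that is hydrolysed on work-up; no other alkyl ether is present, and the low temperature and the absence of base are meant to keep the benzylic O1–C2 bond closed and C2 (S).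

## Compound list

1 | 2,4,6-trihydroxyacetophenone | CC(=O)c1c(O)cc(O)cc1O | starting material
2 | 1-[2,6-dihydroxy-4-(methoxymethoxy)phenyl]ethanone | CC(=O)c1c(O)cc(OCOC)cc1O | intermediate
3 | 1-[2-hydroxy-6-methoxy-4-(methoxymethoxy)phenyl]ethanone | CC(=O)c1c(O)cc(OCOC)cc1OC | intermediate
4 | 1-[2-hydroxy-3-iodo-6-methoxy-4-(methoxymethoxy)phenyl]ethanone | CC(=O)c1c(O)c(I)c(OCOC)cc1OC | intermediate
5 | 1-[2-(benzyloxy)-3-iodo-6-methoxy-4-(methoxymethoxy)phenyl]ethanone | CC(=O)c1c(OCc2ccccc2)c(I)c(OCOC)cc1OC | intermediate
6 | 3,3'-diacetyl-2,2'-bis(benzyloxy)-4,4'-dimethoxy-6,6'-bis(methoxymethoxy)biphenyl | CC(=O)c1c(OC)cc(OCOC)c(c1OCc1ccccc1)-c1c(OCOC)cc(OC)c(C(C)=O)c1OCc1ccccc1 | intermediate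
7 | 3,3'-diacetyl-4,4'-dimethoxy-6,6'-bis(methoxymethoxy)biphenyl-2,2'-diol | CC(=O)c1c(OC)cc(OCOC)c(c1O)-c1c(OCOC)cc(OC)c(C(C)=O)c1O | intermediate
8 | 4-hydroxybenzaldehyde | O=Cc1ccc(O)cc1 | starting material
9 | 4-(methoxymethoxy)benzaldehyde | COCOc1ccc(C=O)cc1 | intermediate
10 | bis-chalcone, (2E,2'E)-1,1'-[2,2'-dihydroxy-4,4'-dimethoxy-6,6'-bis(methoxymethoxy)biphenyl-3,3'-diyl]bis{3-[4-(methoxymethoxy)phenyl]prop-2-en-1-one} | O=C(/C=C/c1ccc(OCOC)cc1)c1c(OC)cc(OCOC)c(c1O)-c1c(OCOC)cc(OC)c(C(=O)/C=C/c2ccc(OCOC)cc2)c1O | intermediate
11 | MOM-protected (E)-chalcone–flavone | O=C(/C=C/c1ccc(OCOC)cc1)c1c(O)c(-c2c(OCOC)cc(OC)c3c(=O)cc(-c4ccc(OCOC)cc4)oc23)c(OCOC)cc1OC | intermediate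
12 | (E)-chalcone–flavone, key-step precursor | O=C(/C=C/c1ccc(O)cc1)c1c(O)c(-c2c(O)cc(OC)c3c(=O)cc(-c4ccc(O)cc4)oc23)c(O)cc1OC | intermediate
13 | (2S)-5,5''-di-O-methyl ether of the target, key-step product | O=C1C[C@@H](c2ccc(O)cc2)Oc2c1c(OC)cc(O)c2-c1c(O)cc(OC)c2c(=O)cc(-c3ccc(O)cc3)oc12 | intermediate
14 | (2S)-naringenin-(8→8'')-apigenin, CNP0339995.1 | O=C1C[C@@H](c2ccc(O)cc2)Oc2c1c(O)cc(O)c2-c1c(O)cc(O)c2c(=O)cc(-c3ccc(O)cc3)oc12 | target

## Step count and risks

Total step count: 12.
Longest linear sequence: 11 (steps 1–6 and 8–12; step 7 is the side branch).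

**1) Step 11 (key step, new method).**
- What may go wrong: the large 3'-flavonyl substituent or the 6'-methoxy group may prevent productive binding. Turnover would then be so slow that the uncatalysed, non-selective closure takes over and the enantiomeric purity erodes. One atropisomer may also be processed much more slowly than the other.
- Fallback (known chemistry; sets out from 12, returns at 13): 12 is closed without stereocontrol by the usual base-mediated oxa-Michael cyclisation of 2'-hydroxychalcones (NaOAc, EtOH, reflux) to the (2RS)-flavanone–flavone F1. Preparative HPLC on a polysaccharide chiral stationary phase, a standard way to resolve flavanones, gives 13. The unwanted (2R)-flavanone–flavone F2 goes back to the same base treatment, which equilibrates C2 through the chalcone, and is resolved again.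

**2) Step 9.**
- What may go wrong: nothing differentiates the two halves, so over-oxidation runs alongside the wanted reaction. Partial MOM loss and thermal closure of the remaining chalcone half in hot DMSO would complicate the separation.
- Fallback (sets out from 4, 5 and 9, returns at 11): the two halves are made different before they are joined.
  - Claisen–Schmidt condensation of 4 with 9 (KOH, EtOH) gives the 3'-iodochalcone F3.
  - F3 is taken to full conversion with I2 in DMSO to the 8-iodoflavone F4.
  - Miyaura borylation (B2pin2, PdCl2(dppf), KOAc, dioxane) gives the flavone-8-boronic pinacol ester F5.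
  - Suzuki–Miyaura coupling with 5 (Pd(OAc)2, SPhos, K3PO4, toluene–water) gives the benzyl-protected flavone–acetophenone biaryl F6.
  - Hydrogenolysis (H2, Pd/C, EtOAc) gives the flavone–hydroxyacetophenone biaryl F7.
  - One Claisen–Schmidt condensation of F7 with 9 delivers 11.

**3) Step 12.**
- What may go wrong: the Lewis acid may ionise the benzylic O1–C2 bond, assisted by the para-oxygenated B ring, or cause retro-oxa-Michael opening. Either would erode the configuration at C2. The poor solubility of the tetraphenol in CH2Cl2 may also leave the cleavage incomplete.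
- Fallback (sets out from 13, returns at 14): the four free phenols are first acetylated (Ac2O, pyridine, rt) to the tetraacetate of the dimethyl ether F8. F8 dissolves in CH2Cl2, and its electron-poorer B ring disfavours ionisation at C2. BCl3 at low temperature then gives the 7,7'',4',4'''-tetraacetate of the target F9. Acid-catalysed methanolysis (HCl in MeOH, 0 °C to rt), in which flavanones keep their configuration, gives 14.

## Further compounds

F1 | step 11 | (2RS)-7-hydroxy-8-[7-hydroxy-2-(4-hydroxyphenyl)-5-methoxy-4-oxo-4H-chromen-8-yl]-2-(4-hydroxyphenyl)-5-methoxy-2,3-dihydro-4H-chromen-4-one | O=C1CC(c2ccc(O)cc2)Oc2c1c(OC)cc(O)c2-c1c(O)cc(OC)c2c(=O)cc(-c3ccc(O)cc3)oc12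
F2 | step 11 | (2R)-7-hydroxy-8-[7-hydroxy-2-(4-hydroxyphenyl)-5-methoxy-4-oxo-4H-chromen-8-yl]-2-(4-hydroxyphenyl)-5-methoxy-2,3-dihydro-4H-chromen-4-one | O=C1C[C@H](c2ccc(O)cc2)Oc2c1c(OC)cc(O)c2-c1c(O)cc(OC)c2c(=O)cc(-c3ccc(O)cc3)oc12
F3 | step 9 | (E)-1-[2-hydroxy-3-iodo-6-methoxy-4-(methoxymethoxy)phenyl]-3-[4-(methoxymethoxy)phenyl]prop-2-en-1-one | O=C(/C=C/c1ccc(OCOC)cc1)c1c(O)c(I)c(OCOC)cc1OC
F4 | step 9 | 8-iodo-5-methoxy-7-(methoxymethoxy)-2-[4-(methoxymethoxy)phenyl]-4H-chromen-4-one | COCOc1ccc(cc1)-c1cc(=O)c2c(OC)cc(OCOC)c(I)c2o1
F5 | step 9 | 5-methoxy-7-(methoxymethoxy)-2-[4-(methoxymethoxy)phenyl]-8-(4,4,5,5-tetramethyl-1,3,2-dioxaborolan-2-yl)-4H-chromen-4-one | COCOc1ccc(cc1)-c1cc(=O)c2c(OC)cc(OCOC)c(B3OC(C)(C)C(C)(C)O3)c2o1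
F6 | step 9 | 8-[3-acetyl-2-(benzyloxy)-4-methoxy-6-(methoxymethoxy)phenyl]-5-methoxy-7-(methoxymethoxy)-2-[4-(methoxymethoxy)phenyl]-4H-chromen-4-one | CC(=O)c1c(OCc2ccccc2)c(-c2c(OCOC)cc(OC)c3c(=O)cc(-c4ccc(OCOC)cc4)oc23)c(OCOC)cc1OC
F7 | step 9 | 8-[3-acetyl-2-hydroxy-4-methoxy-6-(methoxymethoxy)phenyl]-5-methoxy-7-(methoxymethoxy)-2-[4-(methoxymethoxy)phenyl]-4H-chromen-4-one | CC(=O)c1c(O)c(-c2c(OCOC)cc(OC)c3c(=O)cc(-c4ccc(OCOC)cc4)oc23)c(OCOC)cc1OC
F8 | step 12 | (2S)-7,7'',4',4'''-tetra-O-acetyl-5,5''-di-O-methyl derivative of the target | O=C1C[C@@H](c2ccc(OC(C)=O)cc2)Oc2c1c(OC)cc(OC(C)=O)c2-c1c(OC(C)=O)cc(OC)c2c(=O)cc(-c3ccc(OC(C)=O)cc3)oc12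
F9 | step 12 | (2S)-7,7'',4',4'''-tetra-O-acetyl derivative of the target | O=C1C[C@@H](c2ccc(OC(C)=O)cc2)Oc2c1c(O)cc(OC(C)=O)c2-c1c(OC(C)=O)cc(O)c2c(=O)cc(-c3ccc(OC(C)=O)cc3)oc12
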